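The route cuts the C9–C10 bond (labdane numbering) by an anionic oxy-Cope rearrangement. The target is a 5-epi-labdane: rings A/B are cis-fused (C5–H and C10–CH3 on one face), with quaternary C10 wedged between C9 and the C4 gem-dimethyl carbon. A 2-alkenylbicyclo[2.2.2]oct-5-en-2-olate can only rearrange to a cis-decalin, so one [3,3] shift joins both fragments, closes ring B, creates C10 and C9 from a (Z)-alkene and fixes the cis fusion; the resulting enolate is hydroxylated in the same flask to set C8. The precursor is carbinol 12, from a catalytic asymmetric Diels–Alder ketone 7 and (Z)-vinyl iodide 10.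

Key step: step 8

Assumption: the SMILES is read literally as a cis-fused (5R,6S,8R,9R,10S,13R) labdane; labdane numbering (C11–C16 side chain, C17 on C8, C18/C19 on C4, C20 on C10; α = face opposite C20) is used for all decalins, and the catalyst enantiomers of steps 3 and 16 follow the accepted face-shielding models (the antipodal catalyst would be used if the observed sense were opposite).

Step 1
Reactants: 1 3,5,5-trimethylcyclohex-3-en-1-one (β-isophorone)
Product: 3 3,5,5-trimethylcyclohexa-1,3-dien-1-yl trifluoromethanesulfonate, via lithium dienolate 2 (not isolated)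
Conditions: LDA, THF, −78 °C; then PhNTf2, −78 °C → rt
Reagents that add atoms: N-phenylbis(trifluoromethanesulfonimide), O=S(=O)(N(c1ccccc1)S(=O)(=O)C(F)(F)F)C(F)(F)F
Why: LDA should remove the doubly activated C2 proton (allylic and α to the carbonyl) of the deconjugated enone to give the fully conjugated dienolate 2, which PhNTf2 traps on oxygen (enol triflate formation).

Step 2
Reactants: 3 3,5,5-trimethylcyclohexa-1,3-dien-1-yl trifluoromethanesulfonate
Product: 4 2,6,6-trimethylcyclohexa-1,3-diene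
Conditions: Pd(OAc)2 (cat.), PPh3, Bu3N, HCO2H, DMF, 60 °C
Reagents that add atoms: none
Why: Oxidative addition of Pd(0) into the dienyl C–O bond, formate-to-hydride exchange and reductive elimination (palladium-catalysed triflate reduction) should give the volatile diene without moving either double bond.

Step 3
Reactants: 4 2,6,6-trimethylcyclohexa-1,3-diene; 5 prop-2-enal (acrolein)
Product: 6 (1S,2S,4R)-5,8,8-trimethylbicyclo[2.2.2]oct-5-ene-2-carbaldehyde
Conditions: (5R)-5-benzyl-2,2,3-trimethylimidazolidin-4-one·HCl (20 mol%), MeCN/H2O 95:5, rt; minor exo adduct removed by chromatography (it would lead to ent-7)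
Reagents that add atoms: none
Why: Iminium-ion activation of acrolein (organocatalytic Diels–Alder reaction) should give the "para" regioisomer, the CH2 terminus of the dienophile bonding to the diene terminus next to the methyl-bearing carbon, which is also the sterically easier union beside the gem-dimethyl group, while the benzyl group of the (5R) catalyst shields one face of the iminium so that C2 becomes S and the endo adduct carries the 1S,4R bridgeheads.

Step 4
Reactants: 6 (1S,2S,4R)-5,8,8-trimethylbicyclo[2.2.2]oct-5-ene-2-carbaldehyde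
Product: 7 (1S,4R)-5,8,8-trimethylbicyclo[2.2.2]oct-5-en-2-one
Conditions: Cu(OAc)2 (cat.), 2,2′-bipyridine, DABCO, O2 (1 atm), DMF, 40 °C
Reagents that add atoms: dioxygen, O=O
Why: Copper-catalysed aerobic oxidative deformylation of the α-branched aldehyde (α-hydroperoxide, then loss of formic acid) makes acrolein a ketene equivalent and should leave the trisubstituted alkene and both bridgehead stereocentres untouched.

Step 5
Reactants: 8 5-[(tert-butyldimethylsilyl)oxy]pentan-1-ol
Product: 9 5-[(tert-butyldimethylsilyl)oxy]pentanal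
Conditions: TEMPO (cat.), PhI(OAc)2, CH2Cl2, rt
Reagents that add atoms: none
Why: TEMPO-catalysed oxidation with a hypervalent iodine co-oxidant should stop at the aldehyde and spare the silyl ether.

Step 6
Reactants: 9 5-[(tert-butyldimethylsilyl)oxy]pentanal
Product: 10 tert-butyl{[(5Z)-6-iodohept-5-en-1-yl]oxy}dimethylsilane
Conditions: [Ph3PCH2CH3]I, n-BuLi, THF, rt; I2, −78 °C; NaHMDS, −20 °C; then 9, −78 °C → rt
Reagents that add atoms: ethyltriphenylphosphonium iodide, CC[P+](c1ccccc1)(c1ccccc1)c1ccccc1.[I-]; iodine, II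
Why: The α-iodo ylide generated in situ should react through the early oxaphosphetane transition state of non-stabilised ylides (Stork–Zhao-type Wittig olefination), which places iodine cis to the alkyl chain and gives the (Z)-2-iodoalkene.

Step 7
Reactants: 10 tert-butyl{[(5Z)-6-iodohept-5-en-1-yl]oxy}dimethylsilane; 7 (1S,4R)-5,8,8-trimethylbicyclo[2.2.2]oct-5-en-2-one
Product: 12 (1S,2R,4R)-2-[(2Z)-7-[(tert-butyldimethylsilyl)oxy]hept-2-en-2-yl]-5,8,8-trimethylbicyclo[2.2.2]oct-5-en-2-ol, via alkenyllithium 11 (not isolated)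
Conditions: t-BuLi (2 equiv), Et2O, −78 °C; then 7, THF, −78 → −20 °C
Reagents that add atoms: none
Why: Iodine–lithium exchange proceeds with retention of alkene geometry, and the alkenyllithium should add to the carbonyl (1,2-addition) from the face of the C5=C6 etheno bridge, away from the dimethylethano bridge, which sets C2 as R with the alkenyl group syn to the ring alkene as the [3,3] shift requires.

Step 8
Reactants: 12 (1S,2R,4R)-2-[(2Z)-7-[(tert-butyldimethylsilyl)oxy]hept-2-en-2-yl]-5,8,8-trimethylbicyclo[2.2.2]oct-5-en-2-ol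
Product: 16 (5R,8S,9R,10S)-14-[(tert-butyldimethylsilyl)oxy]-8-[(trimethylsilyl)oxy]-15,16-dinorlabd-1-en-7-one, via potassium alkoxide 13 (not isolated), via potassium enolate 14 (not isolated), via potassium ketol alkoxide 15 (not isolated)
Conditions: KHMDS, 18-crown-6, THF, 0 → 50 °C; then 2-(phenylsulfonyl)-3-phenyloxaziridine, −78 °C; then TMSCl, −78 → 0 °C
Reagents that add atoms: 2-(phenylsulfonyl)-3-phenyloxaziridine, O=S(=O)(N1OC1c1ccccc1)c1ccccc1; chlorotrimethylsilane, C[Si](C)(C)Cl
Why: Deprotonation gives tertiary potassium alkoxide 13, whose C1–C2 bond (bicycle numbering) is weakened by the oxyanion, so that the 1,5-diene C3′=C2′–C2–C1–C6=C5 should undergo a concerted [3,3] shift (anionic oxy-Cope rearrangement, the reaction type established for 2-vinylbicyclo[2.2.2]oct-5-en-2-olates) that breaks C1–C2 and forms C3′–C5, which is C9–C10 of the labdane. Ring B is closed by this bond through the boat-like, suprafacial six-centre array that the bicycle enforces, and the carbocycle formerly spanned by the etheno and dimethylethano bridges becomes ring A. C10 becomes quaternary and cis to C5–H because the alkenyl terminus can reach only the face of the C5=C6 π bond that looks toward the carbinol bridge; C9 follows from the (Z) geometry, which in the boat places C11 inside and therefore on the face of the C10 methyl group; C5 is the bridgehead fixed in step 3 and is not touched. The tetrasubstituted C7=C8 enolate 14 is formed regiospecifically and should be hydroxylated at C8 anti to the C9 chain, which A1,2 strain with C17 holds pseudoaxial, giving the 8α-oxygen that TMSCl then caps. The step needs the [3,3] shift to win over β-fragmentation or a [1,3] shift and needs the (Z) geometry intact; the syn alkenyl/etheno arrangement from step 7 and the poor leaving-group ability of a vinyl anion secure the former, and the A1,3 strain of the inside substituent is already present in the ground state, so it should slow but not divert the rearrangement.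

Step 9
Reactants: 16 (5R,8S,9R,10S)-14-[(tert-butyldimethylsilyl)oxy]-8-[(trimethylsilyl)oxy]-15,16-dinorlabd-1-en-7-one
Product: 17 (5R,8S,9R,10S)-14-[(tert-butyldimethylsilyl)oxy]-8-[(trimethylsilyl)oxy]-15,16-dinorlabdan-7-one
Conditions: H2 (1 atm), 10% Pd/C, EtOAc, rt
Reagents that add atoms: none
Why: Heterogeneous hydrogenation should saturate the only C=C bond (C1=C2), which is why the side-chain vinyl group is built only after this step.

Step 10
Reactants: 17 (5R,8S,9R,10S)-14-[(tert-butyldimethylsilyl)oxy]-8-[(trimethylsilyl)oxy]-15,16-dinorlabdan-7-one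
Product: 19 (5R,8S,9R,10S)-14-[(tert-butyldimethylsilyl)oxy]-8-[(trimethylsilyl)oxy]-15,16-dinorlabd-6-en-7-yl trifluoromethanesulfonate, via potassium enolate 18 (not isolated)
Conditions: KHMDS, THF, −78 °C; then PhNTf2, −78 → 0 °C
Reagents that add atoms: N-phenylbis(trifluoromethanesulfonimide), O=S(=O)(N(c1ccccc1)S(=O)(=O)C(F)(F)F)C(F)(F)F
Why: Ketone 17 can enolise only toward C6 because C8 is fully substituted, so O-triflation of enolate 18 should give a single enol triflate without touching C5 (enol triflate formation).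

Step 11
Reactants: 19 (5R,8S,9R,10S)-14-[(tert-butyldimethylsilyl)oxy]-8-[(trimethylsilyl)oxy]-15,16-dinorlabd-6-en-7-yl trifluoromethanesulfonate
Product: 21 (5R,8R,9R,10S)-14-[(tert-butyldimethylsilyl)oxy]-15,16-dinorlabd-6-en-8-ol, via silyl ether 20 (not isolated)
Conditions: Pd(OAc)2 (cat.), PPh3, Bu3N, HCO2H, DMF, 60 °C; then K2CO3, MeOH, rt
Reagents that add atoms: none
Why: Palladium-catalysed formate reduction of the enol triflate should give the C6=C7 alkene regiospecifically, and methanolysis then removes only the labile tertiary TMS ether to free the allylic alcohol.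

Step 12
Reactants: 21 (5R,8R,9R,10S)-14-[(tert-butyldimethylsilyl)oxy]-15,16-dinorlabd-6-en-8-ol
Product: 24 (5R,6S,8R,9R,10S)-14-[(tert-butyldimethylsilyl)oxy]-15,16-dinorlabdane-6,8-diol, via hydrosilyl ether 22 (not isolated), via oxasilolane 23 (not isolated)
Conditions: Me2SiHCl, Et3N, DMAP (cat.), CH2Cl2, 0 °C → rt; then Pt2(dvs)3 (cat.), toluene, 60 °C; then 30% H2O2, KF, KHCO3, THF/MeOH, rt
Reagents that add atoms: hydrogen peroxide, OO
Why: The silicon hydride tethered to O8 can reach only C6 and only from the α face (5-endo intramolecular hydrosilylation of an allylic alcohol), and Tamao–Fleming oxidation with retention should therefore give the 6α,8α-syn-1,3-diol with C6 as S.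

Step 13
Reactants: 24 (5R,6S,8R,9R,10S)-14-[(tert-butyldimethylsilyl)oxy]-15,16-dinorlabdane-6,8-diol; 25 (2Z)-2-methylbut-2-enoic acid (angelic acid)
Product: 26 (5R,6S,8R,9R,10S)-14-[(tert-butyldimethylsilyl)oxy]-8-hydroxy-15,16-dinorlabdan-6-yl (2Z)-2-methylbut-2-enoate
Conditions: 25, 2,4,6-trichlorobenzoyl chloride, Et3N, toluene, rt; then 24, DMAP, toluene, 40 °C
Reagents that add atoms: none
Why: Yamaguchi esterification through the mixed anhydride should acylate the secondary C6 hydroxyl in preference to the tertiary C8 hydroxyl, and it is chosen because it transfers the angeloyl group without Z to E isomerisation.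

Step 14
Reactants: 26 (5R,6S,8R,9R,10S)-14-[(tert-butyldimethylsilyl)oxy]-8-hydroxy-15,16-dinorlabdan-6-yl (2Z)-2-methylbut-2-enoate
Product: 27 (5R,6S,8R,9R,10S)-8,14-dihydroxy-15,16-dinorlabdan-6-yl (2Z)-2-methylbut-2-enoate
Conditions: HF·pyridine, pyridine, THF, 0 °C → rt
Reagents that add atoms: none
Why: Buffered fluoride should cleave the primary silyl ether (desilylation) and leave the angelate and the tertiary alcohol alone.

Step 15
Reactants: 27 (5R,6S,8R,9R,10S)-8,14-dihydroxy-15,16-dinorlabdan-6-yl (2Z)-2-methylbut-2-enoate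
Product: 28 (5R,6S,8R,9R,10S)-8-hydroxy-14-oxo-15,16-dinorlabdan-6-yl (2Z)-2-methylbut-2-enoate
Conditions: TEMPO (cat.), PhI(OAc)2, CH2Cl2, rt
Reagents that add atoms: none
Why: Oxoammonium oxidation should stop at the aldehyde and cannot oxidise the tertiary alcohol.

Step 16
Reactants: 28 (5R,6S,8R,9R,10S)-8-hydroxy-14-oxo-15,16-dinorlabdan-6-yl (2Z)-2-methylbut-2-enoate
Product: 29 (5R,6S,8R,9R,10S,13S)-8,16-dihydroxy-14-oxo-15-norlabdan-6-yl (2Z)-2-methylbut-2-enoate
Conditions: (R)-2-[diphenyl(trimethylsilyloxy)methyl]pyrrolidine (20 mol%), 37% aq. HCHO, pH 7 phosphate buffer, toluene, rt; used crude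
Reagents that add atoms: formaldehyde, C=O
Why: The (E)-enamine of 28 is shielded on one face by the diphenyl(silyloxy)methyl group of the (R) catalyst, so formaldehyde should add to the other face (organocatalytic cross-aldol α-hydroxymethylation) and set C13 independently of the remote ring stereocentres; the product is 13S by the CIP rules but already has the spatial arrangement of the target.

Step 17
Reactants: 29 (5R,6S,8R,9R,10S,13S)-8,16-dihydroxy-14-oxo-15-norlabdan-6-yl (2Z)-2-methylbut-2-enoate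
Product: 30 (5R,6S,8R,9R,10S,13R)-8,16-dihydroxylabd-14-en-6-yl (2Z)-2-methylbut-2-enoate (CNP0177054.1)
Conditions: Zn, CH2Br2, TiCl4, THF/CH2Cl2, 0 °C → rt
Reagents that add atoms: dibromomethane, BrCBr
Why: Takai–Lombardo methylenation with the non-basic zinc/titanium methylene reagent should convert the aldehyde into the vinyl group without epimerising C13, eliminating the β-hydroxyl or attacking the angelate.

Compound list
1 | 3,5,5-trimethylcyclohex-3-en-1-one (β-isophorone) | CC1=CC(C)(C)CC(=O)C1 | starting material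
2 | lithium 3,5,5-trimethylcyclohexa-1,3-dien-1-olate | [Li+].[O-]C1=CC(C)=CC(C)(C)C1 | intermediate
3 | 3,5,5-trimethylcyclohexa-1,3-dien-1-yl trifluoromethanesulfonate | CC1=CC(C)(C)CC(OS(=O)(=O)C(F)(F)F)=C1 | intermediate
4 | 2,6,6-trimethylcyclohexa-1,3-diene | CC1=CC(C)(C)CC=C1 | intermediate
5 | prop-2-enal (acrolein) | C=CC=O | starting material
6 | (1S,2S,4R)-5,8,8-trimethylbicyclo[2.2.2]oct-5-ene-2-carbaldehyde (CHO syn to the C5=C6 bridge) | O=C[C@H]1C[C@H]2C(C)=C[C@@H]1CC2(C)C | intermediate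
7 | (1S,4R)-5,8,8-trimethylbicyclo[2.2.2]oct-5-en-2-one | O=C1C[C@H]2C(C)=C[C@@H]1CC2(C)C | intermediate
8 | 5-[(tert-butyldimethylsilyl)oxy]pentan-1-ol | CC(C)(C)[Si](C)(C)OCCCCCO | starting material
9 | 5-[(tert-butyldimethylsilyl)oxy]pentanal | CC(C)(C)[Si](C)(C)OCCCCC=O | intermediate
10 | tert-butyl{[(5Z)-6-iodohept-5-en-1-yl]oxy}dimethylsilane | CC(C)(C)[Si](C)(C)OCCCC/C=C(/C)I | intermediate
11 | [(2E)-7-[(tert-butyldimethylsilyl)oxy]hept-2-en-2-yl]lithium (Li cis to the chain) | [Li]/C(C)=C\CCCCO[Si](C)(C)C(C)(C)C | intermediate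
12 | (1S,2R,4R)-2-[(2Z)-7-[(tert-butyldimethylsilyl)oxy]hept-2-en-2-yl]-5,8,8-trimethylbicyclo[2.2.2]oct-5-en-2-ol (alkenyl syn to the C5=C6 bridge) | O[C@]1(/C(C)=C\CCCCO[Si](C)(C)C(C)(C)C)C[C@H]2C(C)=C[C@@H]1CC2(C)C | intermediate
13 | potassium (1S,2R,4R)-2-[(2Z)-7-[(tert-butyldimethylsilyl)oxy]hept-2-en-2-yl]-5,8,8-trimethylbicyclo[2.2.2]oct-5-en-2-olate | [K+].[O-][C@]1(/C(C)=C\CCCCO[Si](C)(C)C(C)(C)C)C[C@H]2C(C)=C[C@@H]1CC2(C)C | intermediate
14 | potassium (5R,9R,10S)-14-[(tert-butyldimethylsilyl)oxy]-15,16-dinorlabda-1,7-dien-7-olate (cis-fused) | CC(C)(C)[Si](C)(C)OCCCC[C@@H]1[C@@]2(C)C=CCC(C)(C)[C@H]2CC([O-])=C1C.[K+] | intermediate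
15 | potassium (5R,8S,9R,10S)-14-[(tert-butyldimethylsilyl)oxy]-7-oxo-15,16-dinorlabd-1-en-8-olate (8α-O) | CC(C)(C)[Si](C)(C)OCCCC[C@@H]1[C@@]2(C)C=CCC(C)(C)[C@H]2CC(=O)[C@@]1(C)[O-].[K+] | intermediate
16 | (5R,8S,9R,10S)-14-[(tert-butyldimethylsilyl)oxy]-8-[(trimethylsilyl)oxy]-15,16-dinorlabd-1-en-7-one | CC(C)(C)[Si](C)(C)OCCCC[C@@H]1[C@@]2(C)C=CCC(C)(C)[C@H]2CC(=O)[C@@]1(C)O[Si](C)(C)C | intermediate
17 | (5R,8S,9R,10S)-14-[(tert-butyldimethylsilyl)oxy]-8-[(trimethylsilyl)oxy]-15,16-dinorlabdan-7-one | CC(C)(C)[Si](C)(C)OCCCC[C@@H]1[C@@]2(C)CCCC(C)(C)[C@H]2CC(=O)[C@@]1(C)O[Si](C)(C)C | intermediate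
18 | potassium (5R,8S,9R,10S)-14-[(tert-butyldimethylsilyl)oxy]-8-[(trimethylsilyl)oxy]-15,16-dinorlabd-6-en-7-olate | CC(C)(C)[Si](C)(C)OCCCC[C@@H]1[C@@]2(C)CCCC(C)(C)[C@H]2C=C([O-])[C@@]1(C)O[Si](C)(C)C.[K+] | intermediate
19 | (5R,8S,9R,10S)-14-[(tert-butyldimethylsilyl)oxy]-8-[(trimethylsilyl)oxy]-15,16-dinorlabd-6-en-7-yl trifluoromethanesulfonate | CC(C)(C)[Si](C)(C)OCCCC[C@@H]1[C@@]2(C)CCCC(C)(C)[C@H]2C=C(OS(=O)(=O)C(F)(F)F)[C@@]1(C)O[Si](C)(C)C | intermediate
20 | (5R,8R,9R,10S)-14-[(tert-butyldimethylsilyl)oxy]-8-[(trimethylsilyl)oxy]-15,16-dinorlabd-6-ene | CC(C)(C)[Si](C)(C)OCCCC[C@@H]1[C@@]2(C)CCCC(C)(C)[C@H]2C=C[C@@]1(C)O[Si](C)(C)C | intermediate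
21 | (5R,8R,9R,10S)-14-[(tert-butyldimethylsilyl)oxy]-15,16-dinorlabd-6-en-8-ol | CC(C)(C)[Si](C)(C)OCCCC[C@@H]1[C@@]2(C)CCCC(C)(C)[C@H]2C=C[C@@]1(C)O | intermediate
22 | (5R,8R,9R,10S)-14-[(tert-butyldimethylsilyl)oxy]-8-[(dimethylsilyl)oxy]-15,16-dinorlabd-6-ene | CC(C)(C)[Si](C)(C)OCCCC[C@@H]1[C@@]2(C)CCCC(C)(C)[C@H]2C=C[C@@]1(C)O[SiH](C)C | intermediate
23 | (5R,6S,8R,9R,10R)-14-[(tert-butyldimethylsilyl)oxy]-6,8-[(dimethylsilanediyl)oxy]-15,16-dinorlabdane (Si on C6α, O on C8α) | CC(C)(C)[Si](C)(C)OCCCC[C@@H]1[C@@]2(C)CCCC(C)(C)[C@H]2[C@@H]3C[C@@]1(C)O[Si]3(C)C | intermediate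
24 | (5R,6S,8R,9R,10S)-14-[(tert-butyldimethylsilyl)oxy]-15,16-dinorlabdane-6,8-diol | CC(C)(C)[Si](C)(C)OCCCC[C@@H]1[C@@]2(C)CCCC(C)(C)[C@H]2[C@@H](O)C[C@@]1(C)O | intermediate
25 | (2Z)-2-methylbut-2-enoic acid (angelic acid) | C/C=C(/C)C(=O)O | starting material
26 | (5R,6S,8R,9R,10S)-14-[(tert-butyldimethylsilyl)oxy]-8-hydroxy-15,16-dinorlabdan-6-yl (2Z)-2-methylbut-2-enoate | CC(C)(C)[Si](C)(C)OCCCC[C@@H]1[C@@]2(C)CCCC(C)(C)[C@H]2[C@@H](OC(=O)/C(C)=C\C)C[C@@]1(C)O | intermediate
27 | (5R,6S,8R,9R,10S)-8,14-dihydroxy-15,16-dinorlabdan-6-yl (2Z)-2-methylbut-2-enoate | OCCCC[C@@H]1[C@@]2(C)CCCC(C)(C)[C@H]2[C@@H](OC(=O)/C(C)=C\C)C[C@@]1(C)O | intermediate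
28 | (5R,6S,8R,9R,10S)-8-hydroxy-14-oxo-15,16-dinorlabdan-6-yl (2Z)-2-methylbut-2-enoate | O=CCCC[C@@H]1[C@@]2(C)CCCC(C)(C)[C@H]2[C@@H](OC(=O)/C(C)=C\C)C[C@@]1(C)O | intermediate
29 | (5R,6S,8R,9R,10S,13S)-8,16-dihydroxy-14-oxo-15-norlabdan-6-yl (2Z)-2-methylbut-2-enoate | O=C[C@H](CO)CC[C@@H]1[C@@]2(C)CCCC(C)(C)[C@H]2[C@@H](OC(=O)/C(C)=C\C)C[C@@]1(C)O | intermediate
30 | (5R,6S,8R,9R,10S,13R)-8,16-dihydroxylabd-14-en-6-yl (2Z)-2-methylbut-2-enoate (CNP0177054.1) | C=C[C@H](CO)CC[C@@H]1[C@@]2(C)CCCC(C)(C)[C@H]2[C@@H](OC(=O)/C(C)=C\C)C[C@@]1(C)O | target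

Total step count: 17. Longest linear sequence: 15 steps (steps 1–4 and 7–17, from β-isophorone 1); steps 5 and 6 form the two-step branch to 10.

Steps most likely to fail

Step 8 (key step). The [3,3] shift may be slowed by the inside C11 substituent and by formation of the quaternary centre to the point where β-fragmentation of alkoxide 13 or a [1,3] shift takes over. The fallback sets out from 7 and returns at 16, and sets C9 by conjugate addition instead of by the sigmatropic shift. Isopropenylmagnesium bromide would add to 7 to give (1S,2R,4R)-5,8,8-trimethyl-2-(prop-1-en-2-yl)bicyclo[2.2.2]oct-5-en-2-ol F1, whose potassium alkoxide (KH, 18-crown-6, THF) has no inside substituent and should rearrange readily. Trapping with TMSCl would give the silyl enol ether (4aR,8aS)-2,5,5,8a-tetramethyl-3-[(trimethylsilyl)oxy]-1,4,4a,5,6,8a-hexahydronaphthalene F2, and Saegusa oxidation (Pd(OAc)2, MeCN) the enone (4aR,8aR)-3,4a,8,8-tetramethyl-4a,7,8,8a-tetrahydronaphthalen-2(1H)-one F3. Copper-catalysed conjugate addition of {4-[(tert-butyldimethylsilyl)oxy]butyl}magnesium bromide F4 (from the commercial bromide; CuBr·SMe2, TMSCl, THF, −78 °C) should occur on the convex face, syn to the angular methyl group, and give (5R,9R,10S)-14-[(tert-butyldimethylsilyl)oxy]-7-[(trimethylsilyl)oxy]-15,16-dinorlabda-1,7-diene F5. Rubottom oxidation (dimethyldioxirane, acetone, −78 °C), anti to the new side chain and with silyl migration, would then give 16.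

Step 16. Under amine catalysis the β-hydroxy aldehyde may lose water to the α-methylene aldehyde, C13 may lose its configuration, or the angelate may isomerise. The fallback sets out from 28 and returns at 30, replacing steps 16 and 17. The vinyl group, not the hydroxymethyl group, would be introduced at C13 by enantioselective α-vinylation of 28 under combined copper(I) and chiral secondary-amine catalysis with ethenyl(phenyl)iodonium triflate. This would give (5R,6S,8R,9R,10S,13R)-8-hydroxy-16-oxolabd-14-en-6-yl (2Z)-2-methylbut-2-enoate F7, which would be reduced in the same flask (NaBH4, MeOH, −20 °C) before it can conjugate or epimerise; the former aldehyde carbon becomes C16 of 30.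

Step 12. The 5-endo hydrosilylation of the hindered ring alkene may be slow, so that loss of the Si–H group or intermolecular hydrosilylation competes. The fallback sets out from 21 and returns at 24. Vanadium-catalysed hydroxyl-directed epoxidation (VO(acac)2, t-BuOOH, CH2Cl2) would give (5R,9R,10S)-14-[(tert-butyldimethylsilyl)oxy]-6α,7α-epoxy-15,16-dinorlabdan-8α-ol F6. Reduction with Red-Al in THF should open the epoxide at C7, because the trans-diaxial alternative at C6 is blocked by the two axial methyl groups C17 and C20, and give 24.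

Further compounds
F1 | step 8 | (1S,2R,4R)-5,8,8-trimethyl-2-(prop-1-en-2-yl)bicyclo[2.2.2]oct-5-en-2-ol | O[C@]1(C(C)=C)C[C@H]2C(C)=C[C@@H]1CC2(C)C
F2 | step 8 | (4aR,8aS)-2,5,5,8a-tetramethyl-3-[(trimethylsilyl)oxy]-1,4,4a,5,6,8a-hexahydronaphthalene | C[Si](C)(C)OC1=C(C)C[C@@]2(C)C=CCC(C)(C)[C@H]2C1
F3 | step 8 | (4aR,8aR)-3,4a,8,8-tetramethyl-4a,7,8,8a-tetrahydronaphthalen-2(1H)-one | CC1=C[C@@]2(C)C=CCC(C)(C)[C@H]2CC1=O
F4 | step 8 | {4-[(tert-butyldimethylsilyl)oxy]butyl}magnesium bromide | CC(C)(C)[Si](C)(C)OCCCC[Mg]Br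
F5 | step 8 | (5R,9R,10S)-14-[(tert-butyldimethylsilyl)oxy]-7-[(trimethylsilyl)oxy]-15,16-dinorlabda-1,7-diene | CC(C)(C)[Si](C)(C)OCCCC[C@@H]1[C@@]2(C)C=CCC(C)(C)[C@H]2CC(O[Si](C)(C)C)=C1C
F6 | step 12 | (5R,9R,10S)-14-[(tert-butyldimethylsilyl)oxy]-6α,7α-epoxy-15,16-dinorlabdan-8α-ol | CC(C)(C)[Si](C)(C)OCCCC[C@@H]1[C@@]2(C)CCCC(C)(C)[C@H]2[C@H]3O[C@H]3[C@@]1(C)O
F7 | step 16 | (5R,6S,8R,9R,10S,13R)-8-hydroxy-16-oxolabd-14-en-6-yl (2Z)-2-methylbut-2-enoate | C=C[C@H](C=O)CC[C@@H]1[C@@]2(C)CCCC(C)(C)[C@H]2[C@@H](OC(=O)/C(C)=C\C)C[C@@]1(C)O
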